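**Plan**

1. Numbering: C1 fusion carbon with CH3, C2 CHOAc, C3 CH2, C4 C(OH)(i-Pr), C5 fusion CH, C6 CH–O-veratroyl, C7 CH2, C8(CH3)–C9 oxirane, C10 CHOH; β is the face of the C1 methyl. The oxirane is trans-fused: its oxygen is β on C8 and α on C9.
2. Enabling feature: C1 is quaternary, sits β to a C6 carbonyl through C5 and carries C10 at ketone level. C1–C10 is therefore the bond that a C10 acyl radical makes with the β-carbon of a C5=C1–C6(=O) acylcyclopentene, and it closes the seven-membered ring.
3. Cuts, in retrosynthetic order: C10–H together with O2–acetyl; oxirane O (taken off the (E)-form of the C8=C9 enone); C8=C9; O6–veratroyl and C6–H; C1–C10 (key); C5–C6; C4–i-Pr; C1–CH3.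
4. Forward: the cyclopentene is built from a 4-silyloxycyclopentenone (methyl, bromine, isopropyl), the C6–C10 chain is attached at C5 as a 3-methylglutaryl unit, the cycloheptane is closed by C1–C10, then C6, C8=C9, the oxirane and C10 are set in that order.
5. Stereochemistry: C2 is bought; C4 by addition anti to C2–O; C1 by radical attack anti to C2–OSi; C5 by hydrogen transfer (trans fusion, epimerisable); C6 and C10 by hydride delivered from O4 and O2; C8 and C9 by suprafacial oxygen transfer to the photochemically formed (E)-cycloheptenone.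

Key step: step 8

Remark: an oxirane whose oxygen lies on opposite ring faces at C8 and C9 cannot arise by epoxidising the ring (Z)-alkene, so the oxygen is transferred to the strained (E)-isomer of the enone.

**Route**

Step 1
Reactants: 1 (S)-4-[(tert-butyldimethylsilyl)oxy]cyclopent-2-en-1-one; 2 methyllithium
Product: 3 tert-butyldimethyl{[(1S,2S)-2-methyl-4-[(trimethylsilyl)oxy]cyclopent-3-en-1-yl]oxy}silane (methyl trans to the TBS ether)
Conditions: MeLi, CuI, Et2O, 0 °C; then 1, TMSCl, THF, −78 °C
Reagents that add atoms: methyllithium (2), [Li]C; chlorotrimethylsilane, C[Si](C)(C)Cl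
Why: Conjugate addition of the Gilman cuprate with in situ silyl trapping places the future C1 methyl on the β-carbon, anti to the C2 silyloxy group (a centre erased again in step 2), and fixes the enolate regiospecifically as silyl enol ether 3.

Step 2
Reactants: 3 silyl enol ether
Product: 4 (S)-4-[(tert-butyldimethylsilyl)oxy]-3-methylcyclopent-2-en-1-one
Conditions: Pd(OAc)2, MeCN, rt
Reagents that add atoms: none
Why: Saegusa–Ito oxidation: divalent palladium metallates the silyl enol ether at C5 and β-hydride loss from C1 restores the enone, now with methyl on its β-carbon, while C2 is untouched.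

Step 3
Reactants: 4 (S)-4-[(tert-butyldimethylsilyl)oxy]-3-methylcyclopent-2-en-1-one
Product: 6 (S)-2-bromo-4-[(tert-butyldimethylsilyl)oxy]-3-methylcyclopent-2-en-1-one, via dibromo ketone 5 (not isolated)
Conditions: Br2, CH2Cl2, 0 °C; then Et3N, 0 °C to rt
Reagents that add atoms: bromine, BrBr
Why: α-Bromination of an enone by addition–elimination: bromine adds across C5=C1 and Et3N removes HBr by E1cB, leaving bromine on C5; bromide is preferred to iodide because it resists halogen–magnesium exchange in step 4.

Step 4
Reactants: 6 (S)-2-bromo-4-[(tert-butyldimethylsilyl)oxy]-3-methylcyclopent-2-en-1-one; 7 isopropylmagnesium chloride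
Product: 8 (1S,4S)-2-bromo-4-[(tert-butyldimethylsilyl)oxy]-3-methyl-1-(propan-2-yl)cyclopent-2-en-1-ol (OH cis to the TBS ether)
Conditions: i-PrMgCl, CeCl3, THF, −78 °C
Reagents that add atoms: isopropylmagnesium chloride (7), CC(C)[Mg]Cl
Why: Organocerium 1,2-addition to the ketone: the weakly basic cerium reagent avoids enolisation, β-hydride reduction and loss of the silyloxy group, and attacks the carbonyl face anti to the C2 silyloxy group, so C4 forms with OH cis to C2–O and isopropyl trans.

Step 5
Reactants: 8 tertiary alcohol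
Product: 9 tert-butyl{[(1S,4S)-3-bromo-2-methyl-4-(propan-2-yl)-4-[(triethylsilyl)oxy]cyclopent-2-en-1-yl]oxy}dimethylsilane
Conditions: TESOTf, 2,6-lutidine, CH2Cl2, −78 to 0 °C
Reagents that add atoms: triethylsilyl trifluoromethanesulfonate, CC[Si](CC)(CC)OS(=O)(=O)C(F)(F)F
Why: Silylation of a hindered tertiary allylic alcohol with a silyl triflate and 2,6-lutidine; the triethylsilyl group can later be removed beside the secondary TBS ether and meanwhile adds bulk to the β face next to C5.

Step 6
Reactants: 9 alkenyl bromide; 10 3-methylglutaric anhydride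
Product: 12 5-{(3S,5S)-3-[(tert-butyldimethylsilyl)oxy]-2-methyl-5-(propan-2-yl)-5-[(triethylsilyl)oxy]cyclopent-1-en-1-yl}-3-methyl-5-oxopentanoic acid (both C8 epimers), via alkenyllithium 11 (not isolated)
Conditions: t-BuLi, Et2O, −78 °C; then 10, THF, −78 °C; 1 M HCl
Reagents that add atoms: 3-methylglutaric anhydride (10), O=C1CC(C)CC(=O)O1
Why: Bromine–lithium exchange and acylation of the alkenyllithium by a cyclic anhydride, whose ring opening gives a carboxylate that stops the reaction at the ketone; the chain is kept saturated because a (Z)-glutaconyl keto acid would be strongly C7-acidic and would close to a 2-pyranone on activation, and attack at either carbonyl of the meso anhydride gives both C8 epimers, which is harmless since C8 becomes trigonal in step 12.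

Step 7
Reactants: 12 keto acid
Product: 13 Se-phenyl 5-{(3S,5S)-3-[(tert-butyldimethylsilyl)oxy]-2-methyl-5-(propan-2-yl)-5-[(triethylsilyl)oxy]cyclopent-1-en-1-yl}-3-methyl-5-oxopentaneselenoate (both C8 epimers)
Conditions: (PhSe)2, Bu3P, CH2Cl2, rt
Reagents that add atoms: diphenyl diselenide, c1ccc(cc1)[Se][Se]c1ccccc1
Why: Selenoesterification of a carboxylic acid through its acyloxyphosphonium salt (phosphine–diselenide redox condensation), neutral conditions that leave the enone and both silyl ethers alone.

Step 8
Reactants: 13 acyl selenide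
Product: 14 trans-fused 2β-[(tert-butyldimethylsilyl)oxy]-1β,8-dimethyl-4α-(propan-2-yl)-4β-[(triethylsilyl)oxy]-5α-H-perhydroazulene-6,10-dione (target numbering; both C8 epimers)
Conditions: Bu3SnH (slow addition), AIBN, PhH (5 mM), 80 °C
Reagents that add atoms: none
Why: Bu3Sn• takes the phenylseleno group from 13 and the nucleophilic σ-acyl radical at C10 adds to C1, the β-carbon of the C6(=O)–C5=C1 enone, after which the C6-stabilised C5 radical is reduced by Bu3SnH and the chain continues. The closest known reaction type is the stannane-mediated conjugate cyclisation of acyl radicals from Se-phenyl selenoesters onto enones and acrylates, for which seven-membered closures are on record, a fully substituted β-carbon being at the demanding end. The cycloheptane closes 7-endo-trig, the 6-exo alternative (attack at C5) being polarity-mismatched and shielded by the quaternary C4. The C1 centre is set by the adjacent C2 silyloxy group, which blocks the β face so that C10 bonds on the α face and the methyl ends β. C5 is set by hydrogen transfer to the α face, giving the trans fusion, and since C5 is α to the C6 ketone any cis-fused material can be equilibrated toward the isomer with C6 anti to the C4 isopropyl group. The step needs cyclisation to outrun reduction and decarbonylation of the acyl radical, which slow stannane addition at high dilution and the slow CO loss of a primary-alkyl acyl radical should secure; both C8 epimers are expected to cyclise.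

Step 9
Reactants: 14 bis(silyl ether) diketone
Product: 15 trans-fused 2β-[(tert-butyldimethylsilyl)oxy]-4β-hydroxy-1β,8-dimethyl-4α-(propan-2-yl)perhydroazulene-6,10-dione (both C8 epimers)
Conditions: HF·pyridine, pyridine, THF, 0 °C
Reagents that add atoms: none
Why: Fluoride-assisted cleavage of the more labile triethylsilyl ether under buffered HF·pyridine, the neopentyl secondary TBS ether at C2 reacting far more slowly; the weakly acidic medium avoids β-elimination or retro-aldol cleavage of the β-oxygenated C6 ketone.

Step 10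
Reactants: 15 β-hydroxy diketone
Product: 16 trans-fused 2β-[(tert-butyldimethylsilyl)oxy]-4β,6α-dihydroxy-1β,8-dimethyl-4α-(propan-2-yl)perhydroazulen-10-one (both C8 epimers)
Conditions: Me4NBH(OAc)3, MeCN/AcOH, −20 °C
Reagents that add atoms: none
Why: Saksena–Evans hydroxyl-directed reduction: the C4 hydroxyl exchanges onto boron and delivers hydride through a six-membered transition state to the β face of the C6 carbonyl, giving the 6α-alcohol, while the C10 ketone, which has no free β-hydroxyl, is not reduced by the triacetoxyborohydride.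

Step 11
Reactants: 16 diol; 17 3,4-dimethoxybenzoyl chloride
Product: 18 trans-fused 2β-[(tert-butyldimethylsilyl)oxy]-4β-hydroxy-1β,8-dimethyl-4α-(propan-2-yl)-10-oxoperhydroazulen-6α-yl 3,4-dimethoxybenzoate (both C8 epimers)
Conditions: 17, Et3N, DMAP, CH2Cl2, rt
Reagents that add atoms: 3,4-dimethoxybenzoyl chloride (17), COc1ccc(C(=O)Cl)cc1OC
Why: DMAP-catalysed acylation with an acid chloride; C6–OH is the only secondary hydroxyl and the tertiary C4–OH does not react, so the veratroyl group is placed without a selectivity problem.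

Step 12
Reactants: 18 keto ester
Product: 19 trans-fused 2β-[(tert-butyldimethylsilyl)oxy]-4β-hydroxy-1β,8-dimethyl-4α-(propan-2-yl)-10-oxo-8-ene 6α-(3,4-dimethoxybenzoate) (C8=C9 enone, ring (Z)-alkene)
Conditions: IBX, DMSO, 70 °C
Reagents that add atoms: none
Why: IBX-mediated dehydrogenation of a ketone to its enone; C10 can enolise only toward C9 because C1 is quaternary, so the alkene appears at C8=C9, both C8 epimers converge, and C6, now an ester-bearing sp3 carbon, cannot draw the alkene to C7=C8.

Step 13
Reactants: 19 silyl ether enone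
Product: 20 trans-fused 2β,4β-dihydroxy-1β,8-dimethyl-4α-(propan-2-yl)-10-oxo-8-ene 6α-(3,4-dimethoxybenzoate) ((Z)-enone)
Conditions: HF·pyridine, THF, rt
Reagents that add atoms: none
Why: Acidic fluoride cleavage of the remaining silyl ether, done before the oxirane exists so that the strained ring never meets HF; base is avoided because the enone could lose the C6 ester by vinylogous β-elimination or undergo retro-aldol cleavage at C1–C2.

Step 14
Reactants: 20 (Z)-enone diol
Product: 22 trans-fused 8β,9α-epoxy-2β,4β-dihydroxy-1β,8α-dimethyl-4α-(propan-2-yl)-10-oxoperhydroazulen-6α-yl 3,4-dimethoxybenzoate (oxirane oxygen β on C8 and α on C9), via (E)-enone 21 (not isolated)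
Conditions: hν (366 nm), DMDO (acetone solution), CH2Cl2, 5 mM, −78 °C
Reagents that add atoms: dimethyldioxirane, CC1(C)OO1
Why: Proposed new method: light of 366 nm is absorbed only by the enone and should turn it, as cyclohept-2-enones do at low temperature, into the strained (E)-isomer 21, whose twisted, deconjugated C8=C9 bond is far more reactive toward an electrophilic oxidant than the conjugated (Z)-alkene, which dimethyldioxirane should leave untouched at −78 °C; concerted suprafacial oxygen transfer to the open face of 21 keeps C7 and C10 trans on the oxirane, so the oxygen is β on C8 and α on C9 when the twist puts the C8 methyl on the α side and H9 on the β side; the closest known reaction types are the Z-to-E photoisomerisation of cycloheptenones with stereospecific trapping to trans-fused cycloadducts and the dioxirane or peracid epoxidation of trans-cycloalkenes to trans-fused oxiranes, and the step needs the trap to be selective for the (E)-isomer and the (E)-isomer to have the stated twist.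

Step 15
Reactants: 22 trans-epoxy β-hydroxy ketone; 23 acetaldehyde
Product: 24 target: 2β-acetoxy-8β,9α-epoxy-4β,10α-dihydroxy-1β,8α-dimethyl-4α-(propan-2-yl)perhydroazulen-6α-yl 3,4-dimethoxybenzoate (CNP0197096.4, trans-fused oxirane)
Conditions: SmI2 (30 mol %) premixed with MeCHO, THF, −10 °C
Reagents that add atoms: acetaldehyde (23), CC=O
Why: Evans–Tishchenko reduction: the samarium-bound hemiacetal formed from C2–OH and acetaldehyde transfers hydride intramolecularly to the β face of the C10 carbonyl, where O2 lies, giving the 10α-alcohol and leaving the acetate on O2, and the trivalent samarium catalyst is formed from SmI2 and the aldehyde beforehand so that no divalent samarium meets the epoxy ketone.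

**Compound list**

1 | (S)-4-[(tert-butyldimethylsilyl)oxy]cyclopent-2-en-1-one | O=C1C=C[C@@H](O[Si](C)(C)C(C)(C)C)C1 | starting material
2 | methyllithium | [Li]C | starting material
3 | tert-butyldimethyl{[(1S,2S)-2-methyl-4-[(trimethylsilyl)oxy]cyclopent-3-en-1-yl]oxy}silane | C[C@H]1C=C(O[Si](C)(C)C)C[C@@H]1O[Si](C)(C)C(C)(C)C | intermediate
4 | (S)-4-[(tert-butyldimethylsilyl)oxy]-3-methylcyclopent-2-en-1-one | CC1=CC(=O)C[C@@H]1O[Si](C)(C)C(C)(C)C | intermediate
5 | (4S)-2,3-dibromo-4-[(tert-butyldimethylsilyl)oxy]-3-methylcyclopentan-1-one (trans-dibromide, C2 and C3 not assigned) | CC1(Br)C(Br)C(=O)C[C@@H]1O[Si](C)(C)C(C)(C)C | intermediate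
6 | (S)-2-bromo-4-[(tert-butyldimethylsilyl)oxy]-3-methylcyclopent-2-en-1-one | CC1=C(Br)C(=O)C[C@@H]1O[Si](C)(C)C(C)(C)C | intermediate
7 | isopropylmagnesium chloride | CC(C)[Mg]Cl | starting material
8 | (1S,4S)-2-bromo-4-[(tert-butyldimethylsilyl)oxy]-3-methyl-1-(propan-2-yl)cyclopent-2-en-1-ol | CC1=C(Br)[C@@](O)(C(C)C)C[C@@H]1O[Si](C)(C)C(C)(C)C | intermediate
9 | tert-butyl{[(1S,4S)-3-bromo-2-methyl-4-(propan-2-yl)-4-[(triethylsilyl)oxy]cyclopent-2-en-1-yl]oxy}dimethylsilane | CC1=C(Br)[C@@](O[Si](CC)(CC)CC)(C(C)C)C[C@@H]1O[Si](C)(C)C(C)(C)C | intermediate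
10 | 3-methylglutaric anhydride (4-methyloxane-2,6-dione) | O=C1CC(C)CC(=O)O1 | starting material
11 | {(3S,5S)-3-[(tert-butyldimethylsilyl)oxy]-2-methyl-5-(propan-2-yl)-5-[(triethylsilyl)oxy]cyclopent-1-en-1-yl}lithium | CC1=C([Li])[C@@](O[Si](CC)(CC)CC)(C(C)C)C[C@@H]1O[Si](C)(C)C(C)(C)C | intermediate
12 | 5-{(3S,5S)-3-[(tert-butyldimethylsilyl)oxy]-2-methyl-5-(propan-2-yl)-5-[(triethylsilyl)oxy]cyclopent-1-en-1-yl}-3-methyl-5-oxopentanoic acid (both C8 epimers) | CC1=C(C(=O)CC(C)CC(=O)O)[C@@](O[Si](CC)(CC)CC)(C(C)C)C[C@@H]1O[Si](C)(C)C(C)(C)C | intermediate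
13 | Se-phenyl selenoester of 12 (both C8 epimers) | CC1=C(C(=O)CC(C)CC(=O)[Se]c2ccccc2)[C@@](O[Si](CC)(CC)CC)(C(C)C)C[C@@H]1O[Si](C)(C)C(C)(C)C | intermediate
14 | trans-fused 2β-TBS-oxy-4β-TES-oxy-1β,8-dimethyl-4α-isopropyl-5α-H-perhydroazulene-6,10-dione (both C8 epimers) | O=C1CC(C)CC(=O)[C@]2(C)[C@@H](O[Si](C)(C)C(C)(C)C)C[C@](O[Si](CC)(CC)CC)(C(C)C)[C@@H]12 | intermediate
15 | 4β-hydroxy diketone (TES removed; both C8 epimers) | O=C1CC(C)CC(=O)[C@]2(C)[C@@H](O[Si](C)(C)C(C)(C)C)C[C@](O)(C(C)C)[C@@H]12 | intermediate
16 | 4β,6α-diol 10-ketone (both C8 epimers) | O[C@@H]1CC(C)CC(=O)[C@]2(C)[C@@H](O[Si](C)(C)C(C)(C)C)C[C@](O)(C(C)C)[C@@H]12 | intermediate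
17 | 3,4-dimethoxybenzoyl chloride | COc1ccc(C(=O)Cl)cc1OC | starting material
18 | 6α-veratrate 10-ketone (both C8 epimers) | COc1ccc(C(=O)O[C@@H]2CC(C)CC(=O)[C@]3(C)[C@@H](O[Si](C)(C)C(C)(C)C)C[C@](O)(C(C)C)[C@@H]23)cc1OC | intermediate
19 | 6α-veratrate 8-en-10-one, 2β-TBS ether ((Z)-enone) | COc1ccc(C(=O)O[C@@H]2CC(C)=CC(=O)[C@]3(C)[C@@H](O[Si](C)(C)C(C)(C)C)C[C@](O)(C(C)C)[C@@H]23)cc1OC | intermediate
20 | 6α-veratrate 8-en-10-one, 2β,4β-diol ((Z)-enone) | COc1ccc(C(=O)O[C@@H]2CC(C)=CC(=O)[C@]3(C)[C@@H](O)C[C@](O)(C(C)C)[C@@H]23)cc1OC | intermediate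
21 | (E)-isomer of 20 at the ring C8=C9 bond (C7 and C10 trans; C8 methyl on the α side, H9 on the β side) | COc1ccc(C(=O)O[C@@H]2C/C(C)=C/C(=O)[C@]3(C)[C@@H](O)C[C@](O)(C(C)C)[C@@H]23)cc1OC | intermediate
22 | trans-fused 8β,9α-epoxy-10-ketone, 2β,4β-diol, 6α-veratrate | COc1ccc(C(=O)O[C@@H]2C[C@@]3(C)O[C@@H]3C(=O)[C@]3(C)[C@@H](O)C[C@](O)(C(C)C)[C@@H]23)cc1OC | intermediate
23 | acetaldehyde | CC=O | starting material
24 | CNP0197096.4 (2β-acetoxy-8β,9α-epoxy-4β,10α-dihydroxy 6α-veratrate, trans-fused oxirane) | COc1ccc(C(=O)O[C@@H]2C[C@@]3(C)O[C@@H]3[C@H](O)[C@]3(C)[C@@H](OC(C)=O)C[C@](O)(C(C)C)[C@@H]23)cc1OC | target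

**Count**

Total steps: 15. Longest linear sequence: 15 steps (1 to 24).

**Steps most likely to fail**

Step 14. The (E)-enone may return thermally to the (Z)-form, add one of the free hydroxyls or dimerise before oxygen transfer. In addition, the sense of twist of the (E)-alkene, which decides between the 8β,9α- and the 8α,9β-oxirane, is imposed by the ring and may be biased the wrong way by the trans ring fusion. The fallback builds the oxirane by known reactions, one C–O bond at a time with defined configuration; it sets out from 19 and comes back at 22. OsO4 (5 mol %), NMO and citric acid in t-BuOH/H2O should dihydroxylate the enone on the β face, anti to the 6α-ester, to give 8β,9β-diol F1. MsCl and Et3N sulfonylate only the secondary C9 hydroxyl, giving mesylate F2. KOt-Bu in THF at −40 °C then closes the ring by intramolecular Williamson displacement, the C8 alkoxide entering the α-keto carbon C9 from the α face with inversion, to give trans-epoxy ketone silyl ether F3; the ring must twist strongly for this displacement, so a semipinacol shift is the expected competitor. HF·pyridine removes the silyl group and returns to 22.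

Step 8. Addition of the acyl radical to the fully substituted C1 may be slower than hydrogen transfer from the stannane or loss of CO, so that the chain is reduced without ring closure, and hydrogen delivery to C5 may show poor facial selectivity. The fallback sets out from 13 and comes back at 14. Hydrostannolysis of 13 with Bu3SnH under Pd(PPh3)4 catalysis, without a radical initiator, should give keto aldehyde F4. SmI2 with t-BuOH in THF/HMPA then closes the same C1–C10 bond by reductive aldehyde–enone (ketyl–olefin) cyclisation, in which the C10 ketyl is far longer-lived than an acyl radical and the C5 samarium enolate is protonated by the alcohol, giving hydroxy ketone F5. Dess–Martin oxidation of the C10 carbinol returns to 14.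

Step 15. The Lewis-acidic samarium catalyst may open or rearrange the strained oxirane, hemiacetal formation at the neopentyl C2 hydroxyl may be slow, and the acetyl group may migrate from O2 to O10. The fallback sets out from 22 and comes back at 24. Me4NBH(OAc)3 in MeCN with a minimum of AcOH at −40 °C, with hydride delivered from O2 in the same facial sense, should give epoxy triol F6. Ac2O and pyridine then acetylate the C2 hydroxyl, the C10 hydroxyl being flanked by the quaternary C1 and the oxirane, and lead to 24.

**Further compounds**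

F1 | step 14 | 8β,9β-diol of 19 (2β-TBS ether, 10-ketone, 6α-veratrate) | COc1ccc(C(=O)O[C@@H]2C[C@@](C)(O)[C@@H](O)C(=O)[C@]3(C)[C@@H](O[Si](C)(C)C(C)(C)C)C[C@](O)(C(C)C)[C@@H]23)cc1OC
F2 | step 14 | 9β-methanesulfonate of F1 | COc1ccc(C(=O)O[C@@H]2C[C@@](C)(O)[C@@H](OS(C)(=O)=O)C(=O)[C@]3(C)[C@@H](O[Si](C)(C)C(C)(C)C)C[C@](O)(C(C)C)[C@@H]23)cc1OC
F3 | step 14 | 2β-TBS ether of 22 (trans-fused 8β,9α-epoxy-10-ketone) | COc1ccc(C(=O)O[C@@H]2C[C@@]3(C)O[C@@H]3C(=O)[C@]3(C)[C@@H](O[Si](C)(C)C(C)(C)C)C[C@](O)(C(C)C)[C@@H]23)cc1OC
F4 | step 8 | 5-{(3S,5S)-3-[(tert-butyldimethylsilyl)oxy]-2-methyl-5-(propan-2-yl)-5-[(triethylsilyl)oxy]cyclopent-1-en-1-yl}-3-methyl-5-oxopentanal | CC1=C(C(=O)CC(C)CC=O)[C@@](O[Si](CC)(CC)CC)(C(C)C)C[C@@H]1O[Si](C)(C)C(C)(C)C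
F5 | step 8 | 10-hydroxy analogue of 14 (C10 carbinol, either epimer) | O=C1CC(C)CC(O)[C@]2(C)[C@@H](O[Si](C)(C)C(C)(C)C)C[C@](O[Si](CC)(CC)CC)(C(C)C)[C@@H]12
F6 | step 15 | trans-fused 8β,9α-epoxy-2β,4β,10α-triol 6α-veratrate | COc1ccc(C(=O)O[C@@H]2C[C@@]3(C)O[C@@H]3[C@H](O)[C@]3(C)[C@@H](O)C[C@](O)(C(C)C)[C@@H]23)cc1OC
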